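**Retrosynthetic overview**

1. Endgame: the 2-acetate comes from selective acylation of a 2α,3α-diol, the diol from OsO4 on a Δ2 olefin, and C17 from methyl cross-coupling of the Δ7 enol triflate of a C8 ketone whose α-carbon C9 is equilibrated to 9β.
2. Key disconnection (ring A, closed last): the C3–C4 bond. The enabling feature is that C4 with its two methyls hangs on C5 of ring B (C5–C10) and lies 1,3 across C6 from C7, the α-carbon of the C8 oxygen function. A C4–C7 bond, absent from the target, turns ring B plus C4 into the 6,6-dimethylbicyclo[3.1.1]heptan-2-one skeleton of (+)-verbenone.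
3. Forward, heterolysis of that cyclobutane bond (strain release) leaves a Δ7 enol ether and a C4 cation, which a (Z)-vinylsilane on C10 captures. One operation gives ring A, the C4 quaternary carbon, the Δ2 olefin and the ring B enol.
4. Before it: allyl (C1–C3) by conjugate addition to verbenone (sets C10), the side chain C11–C16 by alkylation at C9 with an iodo ester made from methyl hydrogen (R)-3-methylglutarate, then (Z)-silylation of the allyl terminus.
5. Ring order: ring B is present in verbenone from the start; ring A is closed in step 6.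

Key step: step 6

Remark: labdane numbering (C1–C20) is used for all intermediates, also the bicyclic ones (C4 is the gem-dimethyl bridge carbon, C7 the bridgehead next to the C8 carbonyl); 1 and 6 are taken as commercial in the enantiomeric forms shown.

**Step 1**
Reactants: 1 (3R)-5-methoxy-3-methyl-5-oxopentanoic acid (methyl hydrogen (R)-3-methylglutarate)
Product: 3 (4S)-4-methyloxan-2-one, via (3S)-5-hydroxy-3-methylpentanoic acid 2 (not isolated)
Conditions: lithium salt (LiOH, 1 equiv, dried); LiBH4, THF, reflux; then 2 M HCl, rt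
Reagents that add atoms: none
Why: LiBH4 reduces the methyl ester but leaves the lithium carboxylate, and acidification lactonises the hydroxy acid (chemoselective ester reduction, lactonisation); the stereocentre is untouched and only its CIP label changes.

**Step 2**
Reactants: 3 (4S)-4-methyloxan-2-one
Product: 5 methyl (3R)-5-iodo-3-methylpentanoate, via trimethylsilyl (3R)-5-iodo-3-methylpentanoate 4 (not isolated)
Conditions: Me3SiI, CH2Cl2, rt; then MeOH, rt
Reagents that add atoms: iodotrimethylsilane C[Si](C)(C)I; methanol CO
Why: Iodotrimethylsilane silylates the lactone carbonyl oxygen and iodide opens the ring by SN2 attack at the O–CH2 carbon, after which methanol converts the silyl ester into the methyl ester (lactone cleavage, esterification) without touching the stereocentre.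

**Step 3**
Reactants: 6 (1R,5R)-4,6,6-trimethylbicyclo[3.1.1]hept-3-en-2-one ((+)-verbenone)
Product: 8 (1R,4R,5R)-4-allyl-4,6,6-trimethylbicyclo[3.1.1]heptan-2-one, via trimethylsilyl enol ether 7 (not isolated)
Conditions: allylMgBr, CuBr·SMe2, Me3SiCl, THF, −78 °C; then 1 M HCl
Reagents that add atoms: allylmagnesium bromide C=CC[Mg]Br
Why: Me3SiCl-accelerated conjugate addition of an allylcopper reagent to the β,β-disubstituted enone should deliver allyl to C10 from the face opposite the gem-dimethyl bridge (C4), so that the C10 methyl ends up cis to C4 on ring B, the relation that becomes the trans A/B fusion.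

**Step 4**
Reactants: 8 (1R,4R,5R)-4-allyl-4,6,6-trimethylbicyclo[3.1.1]heptan-2-one; 5 methyl (3R)-5-iodo-3-methylpentanoate
Product: 10 methyl (3S)-5-[(1R,3S,4S,5S)-4-allyl-4,6,6-trimethyl-2-oxobicyclo[3.1.1]heptan-3-yl]-3-methylpentanoate (side chain on C9 anti to the gem-dimethyl bridge and cis to the allyl group), via lithium enolate 9 (not isolated)
Conditions: LiN(iPr)2, THF, −78 °C; 5 (1.3 equiv), HMPA, −78 to 0 °C
Reagents that add atoms: none
Why: Enolate alkylation (SN2) can only occur at C9 because C7 is a bridgehead, and the iodide should enter anti to the gem-dimethyl bridge, giving the 9α side chain that is corrected in step 7.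

**Step 5**
Reactants: 10 methyl (3S)-5-[(1R,3S,4S,5S)-4-allyl-4,6,6-trimethyl-2-oxobicyclo[3.1.1]heptan-3-yl]-3-methylpentanoate
Product: 11 methyl (3S)-3-methyl-5-[(1R,3S,4S,5S)-4,6,6-trimethyl-2-oxo-4-[(2Z)-3-(triethylsilyl)prop-2-en-1-yl]bicyclo[3.1.1]heptan-3-yl]pentanoate
Conditions: [Ir(OMe)(cod)]2 (cat.), 4,4′-di-tert-butyl-2,2′-bipyridine, Et3SiH, norbornene, THF, 40 °C
Reagents that add atoms: triethylsilane CC[SiH](CC)CC
Why: Iridium-catalysed dehydrogenative silylation of a terminal olefin with norbornene as hydrogen acceptor is a known route to (Z)-vinylsilanes that should tolerate ketone and ester, and the Z geometry is what the endocyclic cyclisation of step 6 needs.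

**Step 6**
Reactants: 11 methyl (3S)-3-methyl-5-[(1R,3S,4S,5S)-4,6,6-trimethyl-2-oxo-4-[(2Z)-3-(triethylsilyl)prop-2-en-1-yl]bicyclo[3.1.1]heptan-3-yl]pentanoate
Product: 13 methyl (13S)-8-oxo-17-nor-9-epi-labd-2-en-15-oate (trans-fused; 5α-H; 10β-CH3; side chain 9α), via triethylsilyl enol ether 12 (not isolated)
Conditions: Et3SiOTf (0.3 equiv), 2,6-di-tert-butyl-4-methylpyridine (0.1 equiv), CH2Cl2 (0.01 M), −20 °C to rt; then 1 M HCl, THF, 0 °C
Reagents that add atoms: none
Why: Proposed new method: O-silylation of the C8 ketone should give a silyloxycarbenium ion whose strained C7–C4 cyclobutane bond heterolyses (Grob-type fragmentation, driven by release of the four-ring strain) to the Δ7 triethylsilyl enol ether and the tertiary C4 cation, which the (Z)-vinylsilane on C10 captures at its silicon-bearing carbon C3, and loss of Et3Si+ from the β-silyl cation at C2 gives the Δ2 olefin and returns the silyl triflate, so that the step is a catalytic C-to-O silyl-transfer isomerisation. The closest known reaction types are the Lewis acid or iodotrimethylsilane cleavage of nopinone-type cyclobutyl ketones to ring-opened cyclohexenyl enol derivatives whose tertiary cation is trapped by halide or acetate, the acid-mediated opening of 4-substituted pinenes with capture of the same cation by an internal oxygen nucleophile, and vinylsilane-terminated cation–olefin cyclisations; what is new is the union of the ketone-triggered fragmentation with carbon–carbon capture. Ring A closes at the C3–C4 bond by 6-endo-trig attack of the vinylsilane on the cation through a chair transition state. No new stereocentre is formed (C4 bears two methyls and the C7 bridgehead centre is lost), and the trans A/B fusion is inherited from C5 of verbenone and from C10 set in step 3, whose C5–C4 and C10–C1 bonds are trans and diequatorial on ring B. The step needs cleavage of C7–C4 and not C7–C6 (tertiary against primary cation), bond formation at C3 and not C2 (β-silicon effect, for which the Z geometry lets the C–Si bond align with the developing cation, and six- against five-membered ring), and one olefin position in each ring (Δ2 by loss of silicon, Δ7 by the site of the broken bond); high dilution and a trace of hindered pyridine hold back intermolecular alkylation of the enol ether and protodesilylation.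

**Step 7**
Reactants: 13 methyl (13S)-8-oxo-17-nor-9-epi-labd-2-en-15-oate
Product: 14 methyl (13S)-8-oxo-17-norlabd-2-en-15-oate (5α-H; 9α-H; 10β-CH3; side chain 9β)
Conditions: NaOMe (0.2 equiv), MeOH, rt
Reagents that add atoms: none
Why: Base-catalysed epimerisation through the C8 enolate should favour the equatorial 9β side chain, since the axial 9α chain meets H1α, H5α and H7α, and kinetic protonation of the enolate from the α face (opposite the C10 methyl) leads to the same epimer.

**Step 8**
Reactants: 14 methyl (13S)-8-oxo-17-norlabd-2-en-15-oate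
Product: 16 methyl (13S)-8-(trifluoromethanesulfonyloxy)-17-norlabda-2,7-dien-15-oate, via potassium enolate 15 (not isolated)
Conditions: KN(SiMe3)2 (1.05 equiv), THF, −78 °C; PhNTf2, −78 to 0 °C; aq NH4Cl
Reagents that add atoms: N-phenylbis(trifluoromethanesulfonimide) O=S(=O)(N(c1ccccc1)S(=O)(=O)C(F)(F)F)C(F)(F)F
Why: Kinetic deprotonation by the hindered amide base should remove a C7 hydrogen and not the hindered C9 methine, and O-triflation of the enolate then fixes the Δ7 position (enol triflate formation).

**Step 9**
Reactants: 16 methyl (13S)-8-(trifluoromethanesulfonyloxy)-17-norlabda-2,7-dien-15-oate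
Product: 17 methyl (13S)-2α,3α-dihydroxy-8-(trifluoromethanesulfonyloxy)-17-norlabd-7-en-15-oate
Conditions: OsO4 (5 mol%), N-methylmorpholine N-oxide, acetone/H2O, rt
Reagents that add atoms: osmium tetroxide O=[Os](=O)(=O)=O; N-methylmorpholine N-oxide C[N+]1([O-])CCOCC1; water O
Why: Catalytic OsO4 dihydroxylation should attack only the Δ2 olefin, the enol triflate being electron-poor, and from the α face because the axial C19 and C20 methyls shield the β face, which sets C2 and C3 as the cis-2α,3α-diol.

**Step 10**
Reactants: 17 methyl (13S)-2α,3α-dihydroxy-8-(trifluoromethanesulfonyloxy)-17-norlabd-7-en-15-oate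
Product: 18 methyl (13S)-2α,3α-dihydroxylabd-7-en-15-oate
Conditions: Me4Sn, Pd(PPh3)4 (5 mol%), LiCl, DMF, 80 °C
Reagents that add atoms: tetramethylstannane C[Sn](C)(C)C
Why: Stille cross-coupling of the enol triflate with tetramethyltin (LiCl-promoted) should install C17 with the Δ7 position retained and should tolerate the free diol and the ester.

**Step 11**
Reactants: 18 methyl (13S)-2α,3α-dihydroxylabd-7-en-15-oate
Product: 19 methyl (13S)-2α-acetoxy-3α-hydroxylabd-7-en-15-oate (target)
Conditions: Ac2O (1.1 equiv), pyridine, 0 °C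
Reagents that add atoms: acetic anhydride CC(=O)OC(C)=O
Why: Acylation should occur only at the equatorial 2α-hydroxyl, because the axial 3α-hydroxyl next to the C4 gem-dimethyl group is neopentylic and hindered (selective monoacetylation).

**Compound list**

1 | (3R)-5-methoxy-3-methyl-5-oxopentanoic acid | OC(=O)C[C@@H](C)CC(=O)OC | starting material
2 | (3S)-5-hydroxy-3-methylpentanoic acid | OC(=O)C[C@@H](C)CCO | intermediate
3 | (4S)-4-methyloxan-2-one | O=C1C[C@@H](C)CCO1 | intermediate
4 | trimethylsilyl (3R)-5-iodo-3-methylpentanoate | C[Si](C)(C)OC(=O)C[C@@H](C)CCI | intermediate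
5 | methyl (3R)-5-iodo-3-methylpentanoate | COC(=O)C[C@@H](C)CCI | intermediate
6 | (1R,5R)-4,6,6-trimethylbicyclo[3.1.1]hept-3-en-2-one ((+)-verbenone) | CC1=CC(=O)[C@@H]2C[C@H]1C2(C)C | starting material
7 | 4-allyl-4,6,6-trimethyl-2-(trimethylsilyloxy)bicyclo[3.1.1]hept-2-ene (allyl anti to the gem-dimethyl bridge) | C=CC[C@]1(C)C=C(O[Si](C)(C)C)[C@@H]2C[C@H]1C2(C)C | intermediate
8 | (1R,4R,5R)-4-allyl-4,6,6-trimethylbicyclo[3.1.1]heptan-2-one | C=CC[C@]1(C)CC(=O)[C@@H]2C[C@H]1C2(C)C | intermediate
9 | lithium enolate of 8 | C=CC[C@]1(C)C=C(O[Li])[C@@H]2C[C@H]1C2(C)C | intermediate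
10 | methyl (3S)-5-[(1R,3S,4S,5S)-4-allyl-4,6,6-trimethyl-2-oxobicyclo[3.1.1]heptan-3-yl]-3-methylpentanoate | COC(=O)C[C@@H](C)CC[C@@H]1C(=O)[C@@H]2C[C@@H](C2(C)C)[C@]1(C)CC=C | intermediate
11 | methyl (3S)-3-methyl-5-[(1R,3S,4S,5S)-4,6,6-trimethyl-2-oxo-4-[(2Z)-3-(triethylsilyl)prop-2-en-1-yl]bicyclo[3.1.1]heptan-3-yl]pentanoate | COC(=O)C[C@@H](C)CC[C@@H]1C(=O)[C@@H]2C[C@@H](C2(C)C)[C@]1(C)C/C=C\[Si](CC)(CC)CC | intermediate
12 | triethylsilyl Δ7-enol ether of 13 | COC(=O)C[C@@H](C)CC[C@@H]1C(O[Si](CC)(CC)CC)=CC[C@H]2C(C)(C)C=CC[C@]12C | intermediate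
13 | methyl (13S)-8-oxo-17-nor-9-epi-labd-2-en-15-oate (side chain 9α) | COC(=O)C[C@@H](C)CC[C@@H]1C(=O)CC[C@H]2C(C)(C)C=CC[C@]12C | intermediate
14 | methyl (13S)-8-oxo-17-norlabd-2-en-15-oate (side chain 9β) | COC(=O)C[C@@H](C)CC[C@H]1C(=O)CC[C@H]2C(C)(C)C=CC[C@]12C | intermediate
15 | potassium Δ7-enolate of 14 | COC(=O)C[C@@H](C)CC[C@H]1C(O[K])=CC[C@H]2C(C)(C)C=CC[C@]12C | intermediate
16 | methyl (13S)-8-(trifluoromethanesulfonyloxy)-17-norlabda-2,7-dien-15-oate | COC(=O)C[C@@H](C)CC[C@H]1C(OS(=O)(=O)C(F)(F)F)=CC[C@H]2C(C)(C)C=CC[C@]12C | intermediate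
17 | methyl (13S)-2α,3α-dihydroxy-8-(trifluoromethanesulfonyloxy)-17-norlabd-7-en-15-oate | COC(=O)C[C@@H](C)CC[C@H]1C(OS(=O)(=O)C(F)(F)F)=CC[C@H]2C(C)(C)[C@H](O)[C@H](O)C[C@]12C | intermediate
18 | methyl (13S)-2α,3α-dihydroxylabd-7-en-15-oate | COC(=O)C[C@@H](C)CC[C@H]1C(C)=CC[C@H]2C(C)(C)[C@H](O)[C@H](O)C[C@]12C | intermediate
19 | methyl (13S)-2α-acetoxy-3α-hydroxylabd-7-en-15-oate | COC(=O)C[C@@H](C)CC[C@H]1C(C)=CC[C@H]2C(C)(C)[C@H](O)[C@H](OC(C)=O)C[C@]12C | target

**Step count**

Total: 11 steps. Longest linear sequence: 10 steps (steps 1, 2 and 4–11, from 1); from verbenone 6 it is 9 steps (3–11).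

**Steps most likely to fail, with fallbacks**

Step 6 (the proposed new method). The C4 cation may lose a proton (or take a hydride from C5) before it cyclises, the vinylsilane may be protodesilylated or may add to the silyl-activated carbonyl before the cyclobutane opens, or the ketone may simply be silylated towards C9. The fallback separates fragmentation from cyclisation, uses known reaction types only, and sets out from 10. BF3·OEt2, Zn(OAc)2 and Ac2O at rt, the established conditions for cyclobutane cleavage of nopinones, should add the elements of acetic anhydride across the C7–C4 bond and give the ring-opened diacetate F1 (Δ7 enol acetate, tertiary acetate on C4). The iridium-catalysed (Z)-silylation of step 5 should then give vinylsilane F2. SnCl4 in CH2Cl2 at −78 °C should ionise the tertiary acetate, and vinylsilane-terminated cation–olefin cyclisation should give the decalin enol acetate F3. K2CO3 in MeOH cleaves the enol acetate and equilibrates C9, which brings the route back at 14.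

Step 4. C-alkylation at the neopentylic enolate carbon may be too slow, so that O-alkylation, proton transfer or loss of HI from the iodide takes over. The fallback raises the nucleophilicity of C9 through an aza-enolate and sets out from 8. N,N-Dimethylhydrazine (AcOH cat., EtOH, reflux) should give the N,N-dimethylhydrazone F4. LiN(iPr)2 in THF at 0 °C gives the lithiated aza-enolate F5, which should be alkylated by 5 anti to the gem-dimethyl bridge to the alkylated hydrazone F6. Two-phase hydrolysis with aqueous oxalic acid and ether returns the ketone, and the route comes back at 10.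

Step 7. Equilibration at C9 may stop short or settle at an unfavourable ratio if the equatorial preference of the side chain next to the quaternary C10 is small. The fallback sets C9 by kinetic protonation before the ring is opened and sets out from 11. LiN(iPr)2 (THF, −78 °C) gives the lithium enolate F7. Protonation at −78 °C with 2,6-di-tert-butyl-4-methylphenol (then aq NH4Cl) should come from the face opposite the gem-dimethyl bridge and give the C9 epimer F8, with the side chain syn to the bridge (the labdane 9β configuration). Under the conditions of step 6, F8 should give the 9β triethylsilyl enol ether F9 and, after hydrolysis, the route comes back at 14 without an epimerisation step.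

**Further compounds**

F1 | step 6 | methyl 5-[2-acetoxy-5-(2-acetoxypropan-2-yl)-6-allyl-6-methylcyclohex-2-en-1-yl]-3-methylpentanoate (configuration as in 10) | COC(=O)C[C@@H](C)CC[C@@H]1C(OC(C)=O)=CC[C@@H](C(C)(C)OC(C)=O)[C@]1(C)CC=C
F2 | step 6 | (Z)-3-(triethylsilyl)allyl analogue of F1 | COC(=O)C[C@@H](C)CC[C@@H]1C(OC(C)=O)=CC[C@@H](C(C)(C)OC(C)=O)[C@]1(C)C/C=C\[Si](CC)(CC)CC
F3 | step 6 | methyl (13S)-8-acetoxy-17-nor-9-epi-labda-2,7-dien-15-oate | COC(=O)C[C@@H](C)CC[C@@H]1C(OC(C)=O)=CC[C@H]2C(C)(C)C=CC[C@]12C
F4 | step 4 | N,N-dimethylhydrazone of 8 | C=CC[C@]1(C)CC(=NN(C)C)[C@@H]2C[C@H]1C2(C)C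
F5 | step 4 | lithiated aza-enolate of F4 | C=CC[C@]1(C)C=C(N([Li])N(C)C)[C@@H]2C[C@H]1C2(C)C
F6 | step 4 | N,N-dimethylhydrazone of 10 | COC(=O)C[C@@H](C)CC[C@@H]1C(=NN(C)C)[C@@H]2C[C@@H](C2(C)C)[C@]1(C)CC=C
F7 | step 7 | lithium enolate of 11 | COC(=O)C[C@@H](C)CCC1=C(O[Li])[C@@H]2C[C@@H](C2(C)C)[C@]1(C)C/C=C\[Si](CC)(CC)CC
F8 | step 7 | C9 epimer of 11 (side chain syn to the gem-dimethyl bridge) | COC(=O)C[C@@H](C)CC[C@H]1C(=O)[C@@H]2C[C@@H](C2(C)C)[C@]1(C)C/C=C\[Si](CC)(CC)CC
F9 | step 7 | triethylsilyl Δ7-enol ether of 14 | COC(=O)C[C@@H](C)CC[C@H]1C(O[Si](CC)(CC)CC)=CC[C@H]2C(C)(C)C=CC[C@]12C
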